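Both C5 units are disconnected at once: the C8–prenyl bond and the C3′–C bond of the future pyran. Rings A and B are the same 1-alkyl-2,4-dioxygenated benzene with a C5 unit at position 3, so C8–H (between O1 and O7) and C3′–H (between O2′ and O4′) are each the only C–H flanked by two oxygens. A twofold directed ortho-lithiation with copper-mediated prenylation of the (3R)-isoflavan carrying MOM ethers at O7 and O2′ and a SEM ether at O4′ forms both bonds in one flask. The precursor comes from an Evans alkylation and a Pd-catalysed aryl etherification; fluoride, DDQ and mild acid then finish ring D and release the phenols.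

Key step: step 11

Assumption: isoflavan numbering is used (O1, C2, C3, C4, ring A C4a–C8a, ring B C1′–C6′); MOM = methoxymethyl, SEM = 2-(trimethylsilyl)ethoxymethyl; 2,4-dihydroxyacetophenone and 2-bromo-4-hydroxybenzaldehyde are taken as commercial, the first because its chelated 2-OH allows clean differentiation of the two ring B oxygens.

Step 1
Reactants: 1 2,4-dihydroxyacetophenone
Product: 2 1-[2-hydroxy-4-(SEM-oxy)phenyl]ethanone
Conditions: SEMCl (1.05 equiv), i-Pr2NEt, CH2Cl2, 0 °C → rt
Reagents that add atoms: 2-(trimethylsilyl)ethoxymethyl chloride (SEMCl), C[Si](C)(C)CCOCCl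
Why: Williamson-type O-alkylation in which the 2-OH is held in a hydrogen bond to the acetyl C=O, so only the 4-OH (the future O4′) should react.

Step 2
Reactants: 2 1-[2-hydroxy-4-(SEM-oxy)phenyl]ethanone
Product: 3 1-[2-(methoxymethoxy)-4-(SEM-oxy)phenyl]ethanone
Conditions: NaH, MOMCl, DMF, 0 °C → rt
Reagents that add atoms: chloromethyl methyl ether (MOMCl), COCCl
Why: Full deprotonation breaks the chelate and the phenoxide is O-alkylated (Williamson ether synthesis), which fixes the MOM (O2′) / SEM (O4′) pattern of ring B.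

Step 3
Reactants: 3 1-[2-(methoxymethoxy)-4-(SEM-oxy)phenyl]ethanone
Product: 5 2-[2-(methoxymethoxy)-4-(SEM-oxy)phenyl]acetic acid, via 2-[2-(methoxymethoxy)-4-(SEM-oxy)phenyl]-1-(morpholin-4-yl)ethanethione 4 (not isolated)
Conditions: S8, morpholine, 130 °C; then NaOH, EtOH/H2O, reflux; citric acid to pH 4–5, 0 °C
Reagents that add atoms: sodium hydroxide, [Na+].[OH-]; water, O
Why: The Willgerodt–Kindler reaction moves the oxidised carbon to the chain end as the thiomorpholide, and its basic hydrolysis should give the arylacetic acid; both acetals tolerate amine, sulfur and hydroxide, and the cold weak-acid work-up spares them.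

Step 4
Reactants: 5 2-[2-(methoxymethoxy)-4-(SEM-oxy)phenyl]acetic acid; 6 (R)-4-benzyl-2-oxazolidinone
Product: 8 (R)-4-benzyl-3-{2-[2-(methoxymethoxy)-4-(SEM-oxy)phenyl]acetyl}oxazolidin-2-one, via mixed arylacetic pivalic anhydride 7 (not isolated)
Conditions: PivCl, Et3N, THF, −20 °C; then 6, LiCl, −20 °C → rt
Reagents that add atoms: none
Why: N-acylation of the oxazolidinone by the mixed pivalic anhydride, which is attacked at the less hindered arylacetyl carbonyl (standard preparation of Evans imides).

Step 5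
Reactants: 9 2-bromo-4-hydroxybenzaldehyde
Product: 10 2-bromo-4-(methoxymethoxy)benzaldehyde
Conditions: MOMCl, i-Pr2NEt, CH2Cl2, 0 °C → rt
Reagents that add atoms: chloromethyl methyl ether (MOMCl), COCCl
Why: Williamson-type O-alkylation of the only phenol; this oxygen becomes O7 and its MOM group later directs metalation to C8.

Step 6
Reactants: 10 2-bromo-4-(methoxymethoxy)benzaldehyde
Product: 11 [2-bromo-4-(methoxymethoxy)phenyl]methanol
Conditions: NaBH4, MeOH, 0 °C
Reagents that add atoms: none
Why: Borohydride reduction of the aldehyde, which leaves the aryl bromide and the MOM ether untouched.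

Step 7
Reactants: 11 [2-bromo-4-(methoxymethoxy)phenyl]methanol
Product: 12 2-bromo-1-(bromomethyl)-4-(methoxymethoxy)benzene
Conditions: CBr4, PPh3, CH2Cl2, 0 °C
Reagents that add atoms: carbon tetrabromide, BrC(Br)(Br)Br
Why: Appel bromination under neutral conditions keeps the MOM ether, and the ortho bromine tempers the benzylic bromide so that it should be easier to handle than a 2,4-dialkoxybenzyl bromide.

Step 8
Reactants: 8 (R)-4-benzyl-3-{2-[2-(methoxymethoxy)-4-(SEM-oxy)phenyl]acetyl}oxazolidin-2-one; 12 2-bromo-1-(bromomethyl)-4-(methoxymethoxy)benzene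
Product: 14 (R)-4-benzyl-3-{(2R)-3-[2-bromo-4-(methoxymethoxy)phenyl]-2-[2-(methoxymethoxy)-4-(SEM-oxy)phenyl]propanoyl}oxazolidin-2-one, via sodium (Z)-enolate of the imide 13 (not isolated)
Conditions: NaHMDS, THF, −78 °C; then 12, −78 → −30 °C
Reagents that add atoms: none
Why: Evans asymmetric alkylation, in which the chelated Z-enolate is attacked by the benzylic bromide on the face opposite the C4 benzyl group of the (R)-auxiliary; this sets the new centre (the future C3) as R, because the aryl group outranks the incoming CH2Ar.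

Step 9
Reactants: 14 (R)-4-benzyl-3-{(2R)-3-[2-bromo-4-(methoxymethoxy)phenyl]-2-[2-(methoxymethoxy)-4-(SEM-oxy)phenyl]propanoyl}oxazolidin-2-one
Product: 15 (2R)-3-[2-bromo-4-(methoxymethoxy)phenyl]-2-[2-(methoxymethoxy)-4-(SEM-oxy)phenyl]propan-1-ol
Conditions: LiBH4, MeOH (1 equiv), Et2O, 0 °C
Reagents that add atoms: none
Why: Reductive cleavage of the imide to the primary alcohol proceeds without enolisation, so the α-aryl centre should keep its configuration; the aryl bromide is inert and the auxiliary 6 is recovered.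

Step 10
Reactants: 15 (2R)-3-[2-bromo-4-(methoxymethoxy)phenyl]-2-[2-(methoxymethoxy)-4-(SEM-oxy)phenyl]propan-1-ol
Product: 16 (3R)-7,2′-bis(methoxymethoxy)-4′-(SEM-oxy)isoflavan
Conditions: Pd(OAc)2 (5 mol %), 2-(di-tert-butylphosphino)-1,1′-binaphthyl (6 mol %), Cs2CO3, toluene, 70 °C
Reagents that add atoms: none
Why: Intramolecular Buchwald–Hartwig C–O coupling of the primary alcohol with the aryl bromide closes the six-membered ring C (O1–C8a bond); the bulky biaryl phosphine favours C–O reductive elimination over β-hydride elimination, and C3 is not involved.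

Step 11
Reactants: 16 (3R)-7,2′-bis(methoxymethoxy)-4′-(SEM-oxy)isoflavan; 17 prenyl bromide (1-bromo-3-methylbut-2-ene, excess)
Product: 20 (3R)-7,2′-bis(methoxymethoxy)-8,3′-bis(3-methylbut-2-enyl)-4′-(SEM-oxy)isoflavan, via 8,3′-dilithio derivative of the isoflavan 18 (not isolated), via 8,3′-bis(copper(I)) derivative of the isoflavan 19 (not isolated)
Conditions: n-BuLi (3 equiv), TMEDA, THF, −20 → 0 °C; CuBr·SMe2 (3 equiv), −78 → −40 °C; 17 (4 equiv), −78 °C → rt
Reagents that add atoms: none
Why: n-BuLi/TMEDA is pre-complexed by the acetal oxygens and removes the two protons that each lie between two oxygen donors (C8–H between O1 and the O7 MOM ether, C3′–H between the O2′ MOM and O4′ SEM ethers), giving the dilithio species 18; transmetalation to copper(I) gives 19, which attacks prenyl bromide in SN2 fashion at its primary carbon, so that two aryl–CH2 bonds form in one flask. The closest known reaction type is the cooperative directed ortho-metalation of MOM- or SEM-protected resorcinol ethers at the carbon between the oxygens followed by copper-mediated prenylation, here run on both rings at once. No ring closes and no stereocentre is created; ring D follows later from the 3′-prenyl group and O4′. The step needs site selectivity for C8 and C3′ over C6 and C5′, secured by two flanking oxygen donors at each wanted position against one at each unwanted position, and attack at the primary rather than the tertiary end of the allylic bromide, secured by the arylcopper(I) species. The benzylic C3–H and C4–H2 are far less acidic than the doubly flanked aryl C–H, so the (3R) centre should be carried through unchanged, and the substrate holds no other group that reacts with the alkyllithium.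

Step 12
Reactants: 20 (3R)-7,2′-bis(methoxymethoxy)-8,3′-bis(3-methylbut-2-enyl)-4′-(SEM-oxy)isoflavan
Product: 21 (3R)-4′-hydroxy-7,2′-bis(methoxymethoxy)-8,3′-bis(3-methylbut-2-enyl)isoflavan
Conditions: TBAF (6 equiv), DMPU/THF, 70 °C
Reagents that add atoms: none
Why: Fluoride attacks silicon and the SEM group fragments to the 4′-phenoxide (fluoride-induced β-elimination of a 2-silylethyl acetal); MOM ethers and alkenes are inert to fluoride, so only O4′ should be freed.

Step 13
Reactants: 21 (3R)-4′-hydroxy-7,2′-bis(methoxymethoxy)-8,3′-bis(3-methylbut-2-enyl)isoflavan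
Product: 23 (3R)-7-(methoxymethoxy)-3-[5-(methoxymethoxy)-2,2-dimethyl-2H-chromen-6-yl]-8-(3-methylbut-2-enyl)chroman, via ring B o-quinone methide 22 (not isolated)
Conditions: DDQ (1.1 equiv), benzene, 80 °C
Reagents that add atoms: none
Why: DDQ dehydrogenates the o-prenylphenol at its benzylic–allylic CH2 to the o-quinone methide 22, which closes by oxa-6π electrocyclisation to the 2,2-dimethyl-2H-chromene (oxidative cyclisation of o-prenylphenols); O2′ and O7 are capped, so only O4′ can close and the 8-prenyl group should stay open.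

Step 14
Reactants: 23 (3R)-7-(methoxymethoxy)-3-[5-(methoxymethoxy)-2,2-dimethyl-2H-chromen-6-yl]-8-(3-methylbut-2-enyl)chroman
Product: 24 (3R)-3-(5-hydroxy-2,2-dimethyl-2H-chromen-6-yl)-8-(3-methylbut-2-enyl)chroman-7-ol (target)
Conditions: 3 M aq HCl, MeOH, rt → 40 °C
Reagents that add atoms: none
Why: Acid-catalysed methanolysis of the two aryl MOM acetals under dilute, mild conditions, chosen to unmask an o-prenylphenol without hydroalkoxylation of the prenyl or chromene alkene; C3 is not touched.

Compound list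
1 | 2,4-dihydroxyacetophenone | CC(=O)c1ccc(O)cc1O | starting material
2 | 1-[2-hydroxy-4-(SEM-oxy)phenyl]ethanone | CC(=O)c1ccc(OCOCC[Si](C)(C)C)cc1O | intermediate
3 | 1-[2-(methoxymethoxy)-4-(SEM-oxy)phenyl]ethanone | CC(=O)c1ccc(OCOCC[Si](C)(C)C)cc1OCOC | intermediate
4 | 2-[2-(methoxymethoxy)-4-(SEM-oxy)phenyl]-1-(morpholin-4-yl)ethanethione | S=C(Cc1ccc(OCOCC[Si](C)(C)C)cc1OCOC)N1CCOCC1 | intermediate (not isolated)
5 | 2-[2-(methoxymethoxy)-4-(SEM-oxy)phenyl]acetic acid | OC(=O)Cc1ccc(OCOCC[Si](C)(C)C)cc1OCOC | intermediate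
6 | (R)-4-benzyl-2-oxazolidinone | O=C1N[C@H](Cc2ccccc2)CO1 | starting material
7 | [2-(methoxymethoxy)-4-(SEM-oxy)phenyl]acetic pivalic anhydride | CC(C)(C)C(=O)OC(=O)Cc1ccc(OCOCC[Si](C)(C)C)cc1OCOC | intermediate (not isolated)
8 | (R)-4-benzyl-3-{2-[2-(methoxymethoxy)-4-(SEM-oxy)phenyl]acetyl}oxazolidin-2-one | O=C(Cc1ccc(OCOCC[Si](C)(C)C)cc1OCOC)N1[C@H](Cc2ccccc2)COC1=O | intermediate
9 | 2-bromo-4-hydroxybenzaldehyde | O=Cc1ccc(O)cc1Br | starting material
10 | 2-bromo-4-(methoxymethoxy)benzaldehyde | O=Cc1ccc(OCOC)cc1Br | intermediate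
11 | [2-bromo-4-(methoxymethoxy)phenyl]methanol | OCc1ccc(OCOC)cc1Br | intermediate
12 | 2-bromo-1-(bromomethyl)-4-(methoxymethoxy)benzene | BrCc1ccc(OCOC)cc1Br | intermediate
13 | sodium (Z)-enolate of imide 8 | [Na+].[O-]/C(=C\c1ccc(OCOCC[Si](C)(C)C)cc1OCOC)N1[C@H](Cc2ccccc2)COC1=O | intermediate (not isolated)
14 | (R)-4-benzyl-3-{(2R)-3-[2-bromo-4-(methoxymethoxy)phenyl]-2-[2-(methoxymethoxy)-4-(SEM-oxy)phenyl]propanoyl}oxazolidin-2-one | O=C([C@@H](c1ccc(OCOCC[Si](C)(C)C)cc1OCOC)Cc1ccc(OCOC)cc1Br)N1[C@H](Cc2ccccc2)COC1=O | intermediate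
15 | (2R)-3-[2-bromo-4-(methoxymethoxy)phenyl]-2-[2-(methoxymethoxy)-4-(SEM-oxy)phenyl]propan-1-ol | OC[C@@H](c1ccc(OCOCC[Si](C)(C)C)cc1OCOC)Cc1ccc(OCOC)cc1Br | intermediate
16 | (3R)-7,2′-bis(methoxymethoxy)-4′-(SEM-oxy)isoflavan | COCOc1ccc2c(c1)OC[C@@H](c1ccc(OCOCC[Si](C)(C)C)cc1OCOC)C2 | intermediate
17 | prenyl bromide (1-bromo-3-methylbut-2-ene) | CC(C)=CCBr | starting material
18 | 8,3′-dilithio derivative of 16 | [Li]c1c(OCOC)ccc2c1OC[C@@H](c1ccc(OCOCC[Si](C)(C)C)c([Li])c1OCOC)C2 | intermediate (not isolated)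
19 | 8,3′-bis(copper(I)) derivative of 16 | [Cu]c1c(OCOC)ccc2c1OC[C@@H](c1ccc(OCOCC[Si](C)(C)C)c([Cu])c1OCOC)C2 | intermediate (not isolated)
20 | (3R)-7,2′-bis(methoxymethoxy)-8,3′-bis(3-methylbut-2-enyl)-4′-(SEM-oxy)isoflavan | CC(C)=CCc1c(OCOC)ccc2c1OC[C@@H](c1ccc(OCOCC[Si](C)(C)C)c(CC=C(C)C)c1OCOC)C2 | intermediate
21 | (3R)-4′-hydroxy-7,2′-bis(methoxymethoxy)-8,3′-bis(3-methylbut-2-enyl)isoflavan | CC(C)=CCc1c(OCOC)ccc2c1OC[C@@H](c1ccc(O)c(CC=C(C)C)c1OCOC)C2 | intermediate
22 | ring B o-quinone methide of 21 (4′-oxo, 3′-(3-methylbut-2-enylidene)) | CC(C)=CCc1c(OCOC)ccc2c1OC[C@@H](C1=C(OCOC)C(=CC=C(C)C)C(=O)C=C1)C2 | intermediate (not isolated)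
23 | (3R)-7-(methoxymethoxy)-3-[5-(methoxymethoxy)-2,2-dimethyl-2H-chromen-6-yl]-8-(3-methylbut-2-enyl)chroman | CC(C)=CCc1c(OCOC)ccc2c1OC[C@@H](c1ccc3c(c1OCOC)C=CC(C)(C)O3)C2 | intermediate
24 | (3R)-3-(5-hydroxy-2,2-dimethyl-2H-chromen-6-yl)-8-(3-methylbut-2-enyl)chroman-7-ol | CC(C)=CCc1c(O)ccc2c1OC[C@@H](c1ccc3c(c1O)C=CC(C)(C)O3)C2 | target

Total step count: 14. Longest linear sequence: 11 steps (steps 1–4 and 8–14); steps 5–7 make the ring A fragment.

Steps most likely to fail

Step 11. The second metalation on ring A, where one of the two donors is only the ring oxygen O1, may stay incomplete, or part of the arylcopper may attack prenyl bromide at its tertiary end, so that mono-prenylated and 1,1-dimethylallyl material would accompany 20. The fallback sets out from 16 and comes back at 20. The dilithio species 18 is quenched with iodine (THF, −78 °C) to give the (3R)-8,3′-diiodo-7,2′-bis(methoxymethoxy)-4′-(SEM-oxy)isoflavan F1, which can be purified and shows where metalation took place; any mono-iodide can be separated and resubmitted. A twofold Stille coupling with tributyl(3-methylbut-2-enyl)stannane (Pd(PPh3)4, CuI cat., DMF, 80 °C) should then transfer each prenyl group through its primary carbon and give 20.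

Step 13. Hydride abstraction by DDQ at the benzylic C4 or C3 positions or at the 8-prenyl group may compete with formation of the o-quinone methide and lead to over-oxidation. The fallback sets out from 21 and comes back at 23. A non-oxidative selenoetherification with N-(phenylseleno)phthalimide and catalytic camphorsulfonic acid (CH2Cl2, 0 °C), in which only the alkene with an internal nucleophile (the free O4′–H) is captured, should give the 6-endo product (3R)-7-(methoxymethoxy)-3-[5-(methoxymethoxy)-2,2-dimethyl-3-(phenylselanyl)chroman-6-yl]-8-(3-methylbut-2-enyl)chroman F2 as a mixture of epimers at the selenium-bearing carbon. Oxidation with H2O2/pyridine (THF, 0 °C → rt) and syn-elimination of the selenoxide toward the benzylic hydrogen should convert both epimers into the chromene 23.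

Step 10. β-Hydride elimination of the palladium(II) alkoxide may outrun C–O reductive elimination, giving debrominated arene and aldehyde in place of the chroman. The fallback sets out from 15 and comes back at 16. Miyaura borylation of the aryl bromide (B2pin2, Pd(dppf)Cl2, KOAc, dioxane, 85 °C) should give the (2R)-2-[2-(methoxymethoxy)-4-(SEM-oxy)phenyl]-3-[4-(methoxymethoxy)-2-(pinacolboryl)phenyl]propan-1-ol F3. Oxidation (H2O2, NaOH, THF/H2O, 0 °C) should give the (2R)-3-[2-hydroxy-4-(methoxymethoxy)phenyl]-2-[2-(methoxymethoxy)-4-(SEM-oxy)phenyl]propan-1-ol F4. Mitsunobu cyclisation (PPh3, DIAD, THF, 0 °C → rt) then forms the O1–C2 bond by SN2 at the primary carbon, leaves C3 untouched and gives 16.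

Further compounds
F1 | step 11 | (3R)-8,3′-diiodo-7,2′-bis(methoxymethoxy)-4′-(SEM-oxy)isoflavan | Ic1c(OCOC)ccc2c1OC[C@@H](c1ccc(OCOCC[Si](C)(C)C)c(I)c1OCOC)C2
F2 | step 13 | (3R)-7-(methoxymethoxy)-3-[5-(methoxymethoxy)-2,2-dimethyl-3-(phenylselanyl)chroman-6-yl]-8-(3-methylbut-2-enyl)chroman (epimers at C–Se) | CC(C)=CCc1c(OCOC)ccc2c1OC[C@@H](c1ccc3c(c1OCOC)CC([Se]c1ccccc1)C(C)(C)O3)C2
F3 | step 10 | (2R)-2-[2-(methoxymethoxy)-4-(SEM-oxy)phenyl]-3-[4-(methoxymethoxy)-2-(4,4,5,5-tetramethyl-1,3,2-dioxaborolan-2-yl)phenyl]propan-1-ol | OC[C@@H](c1ccc(OCOCC[Si](C)(C)C)cc1OCOC)Cc1ccc(OCOC)cc1B1OC(C)(C)C(C)(C)O1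
F4 | step 10 | (2R)-3-[2-hydroxy-4-(methoxymethoxy)phenyl]-2-[2-(methoxymethoxy)-4-(SEM-oxy)phenyl]propan-1-ol | OC[C@@H](c1ccc(OCOCC[Si](C)(C)C)cc1OCOC)Cc1ccc(OCOC)cc1O
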